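In a one-step world with the working share of the catalyst frozen, rate grows in proportion to the catalyst charge, so a flask's clock is its reading time multiplied by that charge.

all flasks: starting material 0.020 M
- theta: reagent 0.017 M; free catalyst 44 µM; run made earlier
- delta: reagent 0.013 M; free catalyst 44 µM; run made earlier
- maple: reagent 0.0260 M; free catalyst 44 µM; time 5.0 min
- ash: reagent 0.0260 M; free catalyst 30 µM; time 15 min

- theta (time / s: target / %, starting material / %): 10.0: 2.5, 96.1; 12.0: 2.9, 96.0; 25.0: 5.6, 93.9; 60.0: 11.6, 81.8
- delta (time / s: target / %, starting material / %): 10.0: 2.9, 96.8; 20.0: 2.2, 92.7; 40.0: 6.8, 89.0; 60.0: 8.2, 83.6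

(scatter of a reading: 1 percentage point)

- which of the two ends with the higher amount of target, in percent of the starting material charged ("neither" if they lie within 2 percentage points) (maple / ash / neither)
- target at the end, in percent of the starting material charged, maple
- target at the end, in percent of the starting material charged, ash

- no earlier run changes the charge of free catalyst; that part of a forecast is a guess

At 60.0 s, theta held 11.6% target and delta 8.2%, more in the run with more reagent. Maple and ash share one reagent charge, so they differ in catalyst and time. Neither earlier run varied the catalyst, so the clock was my guess.

For maple, 5.0 min at 44 µM made 0.0132 M·s, and for ash, 15 min at 30 µM made 0.0270 M·s. This is the catalyst-time, the reading time multiplied by the catalyst charge; the field calls this variable time normalisation. So ash runs twice as far along, and I expected ash to end higher.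

The forecast said ash, with 47% for maple and 58% for ash, resting on “about twice maple's catalyst-time exposure”.

The flasks gave 54.3% in maple and 73.9% in ash, so ash did end higher, and both values stood above the forecast.

    reagent + free catalyst ⇌ catalyst intermediate A (K = 67.6 L mol⁻¹, k = 9550 L mol⁻¹ min⁻¹)
    catalyst intermediate A ⇌ catalyst intermediate B (K = 2.30, k = 355 min⁻¹)
    starting material + catalyst intermediate B → catalyst intermediate C (k = 25100 L mol⁻¹ min⁻¹)
    catalyst intermediate C → free catalyst + target (k = 267 min⁻¹)
    2 starting material → self-condensation product (k = 2.13 L mol⁻¹ min⁻¹)

Ash read at 7.50 min had a catalyst-time of 0.0135 M·s and held 53.9% target, against 54.3% in maple at 0.0132 M·s. The neighbouring flask, ash with 1.8 × 10⁻⁵ M of free catalyst, has a catalyst-time of 0.0162 M·s. Placed in a straight line between maple and ash, that gives 58.6% target. The neighbouring flask gave 56.8% target, with 12.2% of the starting material left and 31.0% as self-condensation product.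

(The runs are simulated on assumed constants; scatter was added.)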